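The target is what we count, and the question is how steeply its yield climbs with the partner. Every flask starts with the same substrate, and the new flasks differ in c_partner.

| setting | Monday's | Sunday's | west | north | south | south-east |
|---|---|---|---|---|---|---|
| substrate | 0.10 M | 0.10 M | 0.10 M | 0.10 M | 0.10 M | 0.10 M |
| partner | 0.035 M | 0.094 M | 0.0400 M | 0.0600 M | 0.100 M | 0.150 M |
| remark | run made earlier | run made earlier |  |  |  |  |
| time |  |  | 2.5 d | 2.5 d | 2.5 d | 2.5 d |

| run | time / h | target / % |
|---|---|---|
| Monday's | 2.50 | 0.3 |
| Monday's | 4.00 | 0.3 |
| Monday's | 6.00 | 2.3 |
| Monday's | 8.00 | 3.8 |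
| Monday's | 12.0 | 6.8 |
| Monday's | 20.0 | 11.2 |
| Monday's | 30.0 | 14.8 |
| Sunday's | 2.50 | 1.1 |
| Sunday's | 4.00 | 4.8 |
| Sunday's | 6.00 | 6.3 |
| Sunday's | 8.00 | 10.3 |
| Sunday's | 12.0 | 15.9 |
| Sunday's | 20.0 | 25.5 |
| Sunday's | 30.0 | 31.2 |

(readings scatter by 0.5 percentage points)

* amount of target at the end, in percent of the substrate charged for west, north, south, south-east, in this order
* the shape of the row from first to last (hardly changes / falls, then rises / rises, then falls / rises all the way / falls all the way)

- the numbers in the tables scatter by 0.5 percentage points (one standard deviation)
- a reading or a percentage of target counts all its forms, free or not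
- "hardly changes" means that all values lie within two and a half points (for a concentration: within two and a half percent of the largest)

At 30.0 h Monday's run stands at 14.8 % and Sunday's at 31.2 %, with c_partner at 0.035 M and 0.094 M. We call the logarithm of the target ratio over the logarithm of the partner ratio, at equal time and equal substrate, the yield order, an apparent order. These two readings give 0.755.

Now we turn the question round. For a row that falls, the yield order at the asked time would have to be negative. At 30.0 h a negative value would put Sunday's reading below Monday's. It lies 16 percentage points above, and the scatter is 0.5 points, so the gap is larger than the scatter.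

One caution remains. The asked time of 2.5 d is later than the last reading, and south-east is charged with more partner than Sunday's run. Carrying the yield order over is therefore our assumption. On it we expect a row that rises all the way, with last over first at 2.71.

The forecast gives 23 %, 31 %, 39 % and 43 %, and the shape rises all the way. In its words: “The row keeps rising but flattens”. Its last over first is 1.87, flatter than ours.

The flasks give 17.4 %, 24.2 %, 33.9 % and 40.6 %, and the shape rises all the way.

    partner + intermediate → target (k = 1.80 × 10⁻⁴ M⁻¹ s⁻¹)
    target ⇌ isomer of the product (K = 2.10, k = 7.70 × 10⁻⁶ s⁻¹)
    2 intermediate → homo product (k = 1.80 × 10⁻⁴ M⁻¹ s⁻¹)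
    substrate → intermediate (k = 2.20 × 10⁻⁵ s⁻¹)
    substrate + target ⇌ idle adduct, settled at all times (K = 270 M⁻¹)

Last over first is 2.33. At 2.50 d the homo product stands at 52.7 % in west and 16.6 % in south-east. The yield order from west to south-east at 2.5 d is 0.641, lower than the value read from the runs at 30.0 h. Carried from west to north, the value read from the runs gives 23.6 %, and north holds 24.2 %.

(The numbers in the tables were computed with constants of no real substance, and the scatter is random.)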